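## Structural features

The target is a 42-carbon stilbenoid trimer assembled around one benzene ring (the central ring) that keeps a single C–H bond. Two 2,3-dihydrofuran rings, A and B, are fused to the central ring so that their oxygen atoms flank that C–H and their C3 and C3′ atoms flank the opposite ring carbon, which bears a CH2 group. Each dihydrofuran carries a 4-hydroxyphenyl group at C2 and a 3,5-dioxygenated aryl group at C3 in a trans relation, (2R,3R) and (2′R,3′R), so two pairs of adjacent stereocentres sit on the same crowded arene. In ring B the C3′ aryl group (ring F) is tied back through its ortho carbon by an (R)-CH(2,4-dihydroxyphenyl) unit to that CH2 group, which closes a dibenzo-fused seven-membered carbocycle and places the fifth stereocentre in a 1,4-relation to C3′. Fragile points are the eight free phenols, the benzylic C2–O bonds para to a phenol (ionisation by acid, quinone-methide opening by base) and the doubly benzylic C3–H bonds. The real difficulty is to set four aryl-bearing stereocentres in the right absolute and relative sense on two heterocycles that share one ring, and to close the carbocycle on one side only. Without the bridge bond to ring F the core has a twofold axis through the CH2-bearing carbon and the C–H carbon, so most operations can be run twice in one flask. The key step uses the oxidation level of C2 and C2′: each is an O,C,aryl-substituted methine next to a stereodefined C3, that is, the anomeric carbon of a benzo-fused lactol once its aryl group is removed, so both 4-oxyphenyl groups can be added to oxocarbenium ions under control of the neighbouring C3 centres.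

## Logic of the disconnections

26 from 25. The eight phenolic O–H bonds are exchanged for O–CH3 bonds. Free phenols would not survive the organometallic, Lewis-acidic and oxidative steps, whereas aryl methyl ethers are inert to every reagent of the route. No skeletal simplification results, but 25 has no alkene, so the ether cleavage need not coexist with a stilbene. The forward step must cleave eight ethers with a Lewis acid without lasting ionisation of the C2–O bond of ring A.

25 from 24. The bond between ring F and the aryl-bearing methine of the seven-membered ring is cut. It is the bond that a benzylic cation forms with the most electron-rich carbon of the neighbouring arene. The cut removes the carbocycle and one stereocentre and restores the twofold axis: in 24 the two 3,5-dimethoxyphenyl groups are equivalent and either may close. The forward step needs protonation at the alkene carbon next to the central ring, seven-membered closure in preference to other Friedel–Crafts modes, control of the new centre by C3′, and survival of both dihydrofurans in acid.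

24 from 20 and 23 (23 from 21 and 22). The alkene is cut into an aldehyde and a benzylic phosphonate; the C–P bond of 23 is cut in turn. This places the only unsymmetrical part of the molecule in a small reagent and leaves a symmetric core. The olefination must reach a doubly ortho-substituted aldehyde, give the E alkene, and use a base too weak to remove the C3–H protons.

20 from 19 from 18. No skeletal bond is cut; the aldehyde is traced through the alcohol to the ester. The ester is the chosen spectator at this carbon because it survives the preceding steps and is not attacked by arylzinc reagents. The demand is a hydride reduction that reaches a hindered ester and a mild, non-acidic oxidation.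

18 from 13 and 16 (16 from 14). Both C2–aryl bonds are cut. Each C2 then becomes an anomeric carbon, and the two 4-methoxyphenyl groups can be added together, late, to a core whose C3 centres are already fixed. The cut removes two aryl groups and two stereocentres at once and keeps the twofold symmetry. The forward step needs 1,2-trans addition at both oxocarbenium ions, capture faster than loss of the C3 proton, and a nucleophile that outcompetes the substrate's own electron-rich rings.

13 from 12 from 8 (through 11, 10 and 9). The acetyl C–O bonds are cut first. Then the ring O–C2 bonds of 12 are cut, which opens each lactol to a phenol and an aldehyde (11). The aldehyde carbons are traced to nitromethyl groups (9, with masked phenols 8). The nitro group is kept to this point because it is the activating group that allows C3 to be set. The forward sequence must unmask the phenols before the aldehyde appears, so that each α,α-diaryl aldehyde is trapped as the lactol before it can enolise.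

8 from 6 and 7. Both C3–aryl bonds are cut. A catalytic enantioselective conjugate arylation of a nitroalkene makes these bonds and sets both C3 centres by catalyst control in one twofold operation. The demand is Re-face delivery at two hindered, twisted acceptors with little of the meso isomer.

6 from 4 and 5; 4 from 3 from 2 from 1. The two alkene bonds are cut (nitroaldol condensation), then the acetal protecting groups, then the two formyl C–C bonds. Formylation is done on the bis-methyl ether 1, because ether groups direct para and so to the two positions flanking the ester. Free phenols tend to direct ortho, into the position between the two oxygens. The methyl groups next to the formyl groups are then removed by chelation control (3) and replaced by acid-labile acetals (4), which can be taken off later in the presence of the aryl methyl ethers introduced in between.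

## Other disconnections considered

Alternative 1: The cut removes ring F from the seven-membered carbocycle. The two bonds from ring F to the doubly benzylic carbon and to the carbon that will carry the 2,4-dioxyphenyl group are broken, leading back to the indanone keto ester A3 and the aryne precursor A2.
- Forward key step: fluoride would release the aryne from A2. The enolate of A3 should add to the aryne carbon remote from the flanking methoxy group, the aryl anion should close onto the ketone, and fragmentation of the four-membered alkoxide would insert the arene into the C1–C2 bond to give the ring-expanded keto ester A1.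
- In its favour: two C–C bonds and the carbocycle form in one mild, convergent step, the methoxy group steers the regiochemistry, and the ketone and ester of A1 are handles for the 2,4-dioxyphenyl group and for dihydrofuran B.
- Against it here: A1 has no fixed stereocentre (its ester-bearing carbon is enolisable), so all five stereocentres remain to be made one at a time and the absolute configuration needs a separate asymmetric event. Dihydrofuran A has to be built late on the last free position of a crowded central ring, and the twofold symmetry is given up at the start.
- Comparison: on the constitution of the seven-membered ring this plan is the better one, because ring size and attachment points are fixed by the insertion and do not depend on the course of a late cationic closure as in step 14. In mildness and functional-group tolerance of the key event it is the equal of step 9. The chosen plan is stronger on stereocontrol (two centres by catalysis in step 5, two by substrate control in step 9, the fifth by the framework) and on step economy, since every operation before step 13 acts on both halves at once. The sequence from A1 would be linear and unsymmetrical and is judged clearly longer.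

Alternative 2: The cut is the bond between C3 of dihydrofuran A and the central ring, viewed as the result of a 1,2-aryl shift. It leads back to the flavanone A5, in which that arene is still attached to the carbonyl carbon.
- Forward key step: a hypervalent iodine oxidant with an orthoformate and acid would convert A5 into its enol ether and deliver the iodine electrophile to C3 anti to the C2 aryl group. The central arene would then migrate from C4 to C3 with departure of the iodine group, the former carbonyl carbon ending as the ester of the ring-contracted product A4.
- In its favour: the trans relation of A4 is enforced by the anti-periplanar migration, the configuration at C3 is relayed from C2 of an enantioenriched flavanone, and the arene ester is already placed for the later stilbene.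
- Against it here: C3 of A4 carries an ester and not the 3,5-dioxyphenyl group, so a decarboxylative arylation or a de novo arene synthesis is required. The migrating arene of A5 is electron-poor because of its ester, which lowers its migratory aptitude. Flavanones can racemise by reversible ring opening under acid. Only one dihydrofuran is made, and the second must be built beside it later.
- Comparison: in the origin of the 2,3-trans relation this alternative is the better one, since a stereospecific migration is more dependable than steric approach control on a cation as in step 9. In the use of cheap resorcinol-type materials the plans are equal. The chosen plan makes both heterocycles and four stereocentres in two twofold operations and puts the correct aryl group on C3 directly, so it is shorter and needs no functional-group exchange at C3.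

Alternative 3: The cut removes C2 with its aryl group from both dihydrofurans (the C2–C3 and C2–O bonds of each ring). It leads back to the bis(ortho-hydroxybenzhydrol) A7 and two equivalents of the chiral sulfonium salt A8 (or its antipode).
- Forward key step: a carbonate base would dehydrate each hydroxybenzhydrol unit of A7 to an ortho-quinone methide and deprotonate A8. Conjugate addition of the ylide to the exocyclic carbon and displacement of the sulfide by the phenoxide would close each ring, the second quinone methide forming after the first annulation, to give the bis-dihydrofuran stilbene A6.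
- In its favour: four bonds, two rings and four stereocentres arise in one flask, and the trans relation is expected from a reversible betaine and an invertive closure. A6 is the same compound as 24, so steps 14 and 15 would be shared.
- Against it here: both centres of each ring must be set by reagent control from a stoichiometric chiral sulfide acting on a flat quinone methide. This must succeed twice on one ring, the second time beside the new heterocycle and the styryl group. The quinone methides can be intercepted by water, by phenols of a second molecule or by dimerisation, and the stilbene must be carried through the base-mediated step.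
- Comparison: in convergence and step count this alternative is the better one, because it would reach 24 without the sequence of steps 5 to 13. In the expected trans selectivity the plans are equal. The chosen plan separates the two stereochemical problems, setting C3 by a catalytic enantioselective reaction of established scope and C2 by the neighbouring centre. It also works with isolable, configurationally defined intermediates and not with two successive transient quinone methides, which is why it is preferred.

Key step: step 9

Remark 1: the sense of induction of the chiral diene is taken from the accepted insertion model; the antipode that delivers the aryl group to the Re face (priority CH=CHNO2 > aryl > H) of each nitroalkene β-carbon is used, both antipodes being accessible.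
Remark 2: each twofold step consumes two equivalents of its partner; where that partner is a numbered reactant, its second equivalent is entered under the reagents that add atoms. The singly converted species reacts on under the same conditions and is numbered only in step 9, where its independent second ionisation is part of the argument.

Step 1
Reactants: 1 methyl 3,5-dimethoxybenzoate
Product: 2 methyl 2,6-diformyl-3,5-dimethoxybenzoate
Conditions: Cl2CHOMe (5 equiv), TiCl4 (6 equiv), CH2Cl2, 0 °C to 40 °C; then aq. HCl
Reagents that add atoms: dichloromethyl methyl ether (first equivalent), COC(Cl)Cl; dichloromethyl methyl ether (second equivalent), COC(Cl)Cl; water (first equivalent), O; water (second equivalent), O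
Why: Twofold Rieche formylation (electrophilic aromatic substitution); each methoxy group directs para, so the two positions flanking the ester (para to one ether, ortho to the other) should be attacked and the position between the two ethers left alone, the pattern also seen in halogenation of 3,5-dialkoxybenzoates.

Step 2
Reactants: 2 methyl 2,6-diformyl-3,5-dimethoxybenzoate
Product: 3 methyl 2,6-diformyl-3,5-dihydroxybenzoate
Conditions: BCl3 (3 equiv), CH2Cl2, −78 °C to 0 °C; then H2O
Reagents that add atoms: none
Why: Chelation-controlled Lewis-acid ether cleavage: each methoxy group lies ortho to a formyl group, a six-membered boron chelate forms and chloride removes only these two methyl groups, the ester methyl being left at this temperature.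

Step 3
Reactants: 3 methyl 2,6-diformyl-3,5-dihydroxybenzoate
Product: 4 methyl 2,6-diformyl-3,5-bis(methoxymethoxy)benzoate
Conditions: MOMCl (3 equiv), i-Pr2NEt (4 equiv), CH2Cl2, 0 °C to rt
Reagents that add atoms: chloromethyl methyl ether (first equivalent), COCCl; chloromethyl methyl ether (second equivalent), COCCl
Why: Williamson-type O-alkylation of the acidic formyl-conjugated phenols; the acetals should survive the Henry step and the arylation and can later be removed by acid without touching aryl methyl ethers.

Step 4
Reactants: 4 methyl 2,6-diformyl-3,5-bis(methoxymethoxy)benzoate; 5 nitromethane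
Product: 6 methyl 3,5-bis(methoxymethoxy)-2,6-bis[(E)-2-nitroethenyl]benzoate
Conditions: 5 (solvent, ca. 40 equiv), NH4OAc (1 equiv), 90 °C
Reagents that add atoms: nitromethane (second equivalent), C[N+](=O)[O-]
Why: Twofold Henry (nitroaldol) condensation with dehydration, one nitromethane per formyl group; the conjugated (E)-nitroalkenes are the thermodynamic products, and the hot ammonium acetate medium should drive elimination before the intermediate nitro alcohol can close onto the flanking ester.

Step 5
Reactants: 6 methyl 3,5-bis(methoxymethoxy)-2,6-bis[(E)-2-nitroethenyl]benzoate; 7 3,5-dimethoxyphenylboronic acid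
Product: 8 methyl 2,6-bis[(1R)-1-(3,5-dimethoxyphenyl)-2-nitroethyl]-3,5-bis(methoxymethoxy)benzoate
Conditions: 7 (5 equiv), [RhCl(C2H4)2]2 (5 mol %), chiral 3,6-diphenylbicyclo[3.3.0]octa-2,5-diene (11 mol %), KHF2 (aq.), toluene, rt to 40 °C
Reagents that add atoms: 3,5-dimethoxyphenylboronic acid (second equivalent), COc1cc(OC)cc(B(O)O)c1
Why: Rhodium-catalysed asymmetric conjugate arylation of β-aryl nitroalkenes (Hayashi–Miyaura type): transmetalation gives an aryl complex of monovalent rhodium on the chiral diene, which inserts each nitroalkene from the Re face of the β-carbon and so should set both diarylmethine centres as R under catalyst control; the meso isomer needs one mismatched event and is a separable diastereomer.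

Step 6
Reactants: 8 methyl 2,6-bis[(1R)-1-(3,5-dimethoxyphenyl)-2-nitroethyl]-3,5-bis(methoxymethoxy)benzoate
Product: 12 methyl (3R,5R)-3,5-bis(3,5-dimethoxyphenyl)-2,6-dihydroxy-2,3,5,6-tetrahydrobenzo[1,2-b:5,4-b′]difuran-4-carboxylate (bis-lactol; anomeric mixture), via free bis-phenol 9 (not isolated), via tetrasodium phenoxide-nitronate 10 (not isolated), via open-chain dialdehyde 11 (not isolated)
Conditions: HCl (conc., 6 equiv), MeOH, 45 °C; then NaOMe (excess), 0 °C; then into TiCl3 (aq., 10 equiv), NH4OAc buffer (pH 5–6), THF/H2O, 0 °C to rt
Reagents that add atoms: water (first equivalent), O; water (second equivalent), O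
Why: Acetal methanolysis frees the phenols, methoxide forms the nitronates, and a reductive Nef reaction with trivalent titanium (McMurry variant) reduces each nitronate to the imine, which hydrolyses; each aldehyde should be trapped at once by the neighbouring phenol as a five-membered lactol, so the enolisable α,α-diaryl aldehyde has little lifetime and both C3 centres keep the R configuration.

Step 7
Reactants: 12 bis-lactol
Product: 13 methyl (3R,5R)-2,6-diacetoxy-3,5-bis(3,5-dimethoxyphenyl)-2,3,5,6-tetrahydrobenzo[1,2-b:5,4-b′]difuran-4-carboxylate (anomeric mixture)
Conditions: Ac2O (4 equiv), pyridine (6 equiv), DMAP (5 mol %), CH2Cl2, 0 °C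
Reagents that add atoms: acetic anhydride (first equivalent), CC(=O)OC(C)=O; acetic anhydride (second equivalent), CC(=O)OC(C)=O
Why: O-acylation of the lactol hydroxyl groups; the closed form dominates for a benzo-fused five-membered lactol and the anomeric mixture is used as such.

Step 8
Reactants: 14 4-bromoanisole
Product: 16 bis(4-methoxyphenyl)zinc, via 4-methoxyphenyllithium 15 (not isolated)
Conditions: 14 (2 equiv), n-BuLi (2 equiv), Et2O, −20 °C to 0 °C; ZnCl2 (1 M in Et2O, 1 equiv), 0 °C to rt; solvent exchange to toluene, LiCl filtered off
Reagents that add atoms: 4-bromoanisole (second equivalent), COc1ccc(Br)cc1; zinc chloride, Cl[Zn]Cl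
Why: Bromine–lithium exchange on two equivalents of the aryl bromide followed by transmetalation of both aryllithium equivalents to one zinc centre gives the diarylzinc, used as a toluene solution so that no donor solvent competes for the Lewis acid in the next step.

Step 9
Reactants: 13 bis-lactol diacetate; 16 bis(4-methoxyphenyl)zinc
Product: 18 methyl (2R,3R,5R,6R)-3,5-bis(3,5-dimethoxyphenyl)-2,6-bis(4-methoxyphenyl)-2,3,5,6-tetrahydrobenzo[1,2-b:5,4-b′]difuran-4-carboxylate, via mono-arylated monoacetate 17 (not isolated)
Conditions: 16 (4 equiv), toluene/CH2Cl2, −78 °C; BF3·OEt2 (3 equiv), −78 °C to −20 °C; aq. NH4Cl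
Reagents that add atoms: bis(4-methoxyphenyl)zinc (second equivalent), COc1ccc([Zn]c2ccc(OC)cc2)cc1
Why: BF3 binds each anomeric acetate and ionises it to a benzo-fused oxocarbenium ion, planar at C2, which is attacked by an aryl–zinc bond of a diarylzinc that gives up one aryl group; the two sites react one after the other and independently, the mono-adduct 17 being ionised in the same way. The closest known reaction type is the Lewis-acid-promoted substitution of anomeric acetates by organozinc reagents, as used for C-aryl glycosides and 2-substituted cyclic ethers from lactol acetates. No ring is closed. The two new stereocentres (C2 and C6) are controlled by the neighbouring C3 and C5 centres: the 3,5-dimethoxyphenyl group shields one face of the flat five-membered cation, so the aryl group should enter anti and give the 2,3-trans relation, (2R,3R,5R,6R) overall, while the anomeric configuration of 13 is lost in the cation and plays no role. The step needs capture of the cation to be faster than loss of the doubly benzylic C3 proton, which would aromatise the ring to a benzofuran; for this reason the nucleophile is present in excess before the Lewis acid is added and the temperature is kept low. It also needs the organozinc to outrun Friedel–Crafts attack by dimethoxyphenyl rings of a second molecule and to leave the hindered methyl ester alone, which follows from the high reactivity of diarylzincs toward cations and their low reactivity toward ester carbonyl groups. The ester between the two reacting sites is twisted out of plane and cannot reach C2, so no neighbouring-group participation is expected.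

Step 10
Reactants: 18 bis(trans-2,3-diaryl-dihydrofuran) methyl ester
Product: 19 [(2R,3R,5R,6R)-3,5-bis(3,5-dimethoxyphenyl)-2,6-bis(4-methoxyphenyl)-2,3,5,6-tetrahydrobenzo[1,2-b:5,4-b′]difuran-4-yl]methanol
Conditions: LiAlH4 (3 equiv), THF, 0 °C to rt
Reagents that add atoms: none
Why: Hydride reduction of the ester to the primary benzylic alcohol; LiAlH4 is small enough for the doubly ortho-substituted ester, and aryl ethers, dihydrofurans and stereocentres are inert.

Step 11
Reactants: 19 benzylic alcohol
Product: 20 (2R,3R,5R,6R)-3,5-bis(3,5-dimethoxyphenyl)-2,6-bis(4-methoxyphenyl)-2,3,5,6-tetrahydrobenzo[1,2-b:5,4-b′]difuran-4-carbaldehyde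
Conditions: Dess–Martin periodinane (1.5 equiv), NaHCO3, CH2Cl2, rt
Reagents that add atoms: none
Why: Dess–Martin oxidation of a benzylic alcohol under buffered conditions; no over-oxidation, and the acid-sensitive C2–O bonds do not meet strong acid.

Step 12
Reactants: 21 2,4-dimethoxybenzyl alcohol; 22 triethyl phosphite
Product: 23 diethyl (2,4-dimethoxybenzyl)phosphonate
Conditions: ZnI2 (1.5 equiv), P(OEt)3 (3 equiv), toluene, reflux
Reagents that add atoms: none
Why: Zinc iodide-mediated direct phosphonylation of an electron-rich benzylic alcohol (Michaelis–Arbuzov type), which avoids the unstable 2,4-dimethoxybenzyl halide.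

Step 13
Reactants: 20 aldehyde; 23 diethyl (2,4-dimethoxybenzyl)phosphonate
Product: 24 (2R,3R,5R,6R)-4-[(E)-2-(2,4-dimethoxyphenyl)ethenyl]-3,5-bis(3,5-dimethoxyphenyl)-2,6-bis(4-methoxyphenyl)-2,3,5,6-tetrahydrobenzo[1,2-b:5,4-b′]difuran
Conditions: 23 (1.5 equiv), KOtBu (1.5 equiv), THF, 0 °C; then 20, 0 °C to rt
Reagents that add atoms: none
Why: Horner–Wadsworth–Emmons olefination; the semi-stabilised benzylic phosphonate anion should give the (E)-stilbene, and the preformed anion is too weak a base to remove the C3–H protons.

Step 14
Reactants: 24 twofold-symmetric stilbene
Product: 25 octamethyl ether of the target: (2R,3R)-dihydrofuran A, (2′R,3′R)-dihydrofuran B and (R)-CH(2,4-dimethoxyphenyl) in the seven-membered ring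
Conditions: TFA (10 equiv), CH2Cl2, 0 °C to rt
Reagents that add atoms: none
Why: Cationic Friedel–Crafts alkylation: protonation at the alkene carbon next to the central ring gives the 2,4-dimethoxybenzylic cation, which is attacked by the ortho carbon (ortho and para to methoxy) of one 3,5-dimethoxyphenyl group in a seven-membered (7-endo) closure, the two aryl groups being equivalent through the twofold axis; the new centre should follow from the fixed C3′ centre, because in the folded dibenzocycloheptadiene the aryl group takes the position perpendicular to ring F and the hydrogen the position beside the flanking methoxy group of ring F, which corresponds to R, as in acid-induced closures of related dihydrobenzofuran stilbenes.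

Step 15
Reactants: 25 octamethyl ether
Product: 26 CNP0154047.1 (target)
Conditions: BBr3 (1 M in CH2Cl2, 20 equiv), CH2Cl2, −78 °C to rt; MeOH, then H2O
Reagents that add atoms: none
Why: Lewis-acid cleavage of all eight aryl methyl ethers (boron–oxygen complexation, bromide attack at methyl), the standard last step for permethylated oligostilbenes; no alkene is left to be protonated and no stereocentre takes part in the reaction.

Compound list

1 | methyl 3,5-dimethoxybenzoate | COC(=O)c1cc(OC)cc(OC)c1 | starting material
2 | methyl 2,6-diformyl-3,5-dimethoxybenzoate | COC(=O)c1c(C=O)c(OC)cc(OC)c1C=O | intermediate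
3 | methyl 2,6-diformyl-3,5-dihydroxybenzoate | COC(=O)c1c(C=O)c(O)cc(O)c1C=O | intermediate
4 | methyl 2,6-diformyl-3,5-bis(methoxymethoxy)benzoate | COC(=O)c1c(C=O)c(OCOC)cc(OCOC)c1C=O | intermediate
5 | nitromethane | C[N+](=O)[O-] | starting material
6 | methyl 3,5-bis(methoxymethoxy)-2,6-bis[(E)-2-nitroethenyl]benzoate | COC(=O)c1c(/C=C/[N+](=O)[O-])c(OCOC)cc(OCOC)c1/C=C/[N+](=O)[O-] | intermediate
7 | 3,5-dimethoxyphenylboronic acid | COc1cc(OC)cc(B(O)O)c1 | starting material
8 | methyl 2,6-bis[(1R)-1-(3,5-dimethoxyphenyl)-2-nitroethyl]-3,5-bis(methoxymethoxy)benzoate | COC(=O)c1c([C@@H](c2cc(OC)cc(OC)c2)C[N+](=O)[O-])c(OCOC)cc(OCOC)c1[C@@H](c3cc(OC)cc(OC)c3)C[N+](=O)[O-] | intermediate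
9 | methyl 2,6-bis[(1R)-1-(3,5-dimethoxyphenyl)-2-nitroethyl]-3,5-dihydroxybenzoate (not isolated) | COC(=O)c1c([C@@H](c2cc(OC)cc(OC)c2)C[N+](=O)[O-])c(O)cc(O)c1[C@@H](c3cc(OC)cc(OC)c3)C[N+](=O)[O-] | intermediate
10 | tetrasodium bis-phenoxide bis-nitronate of 9 (not isolated) | COC(=O)c1c([C@@H](c2cc(OC)cc(OC)c2)C=[N+]([O-])[O-])c([O-])cc([O-])c1[C@@H](c3cc(OC)cc(OC)c3)C=[N+]([O-])[O-].[Na+].[Na+].[Na+].[Na+] | intermediate
11 | methyl 2,6-bis[(1R)-1-(3,5-dimethoxyphenyl)-2-oxoethyl]-3,5-dihydroxybenzoate (not isolated) | COC(=O)c1c([C@@H](c2cc(OC)cc(OC)c2)C=O)c(O)cc(O)c1[C@@H](c3cc(OC)cc(OC)c3)C=O | intermediate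
12 | methyl (3R,5R)-3,5-bis(3,5-dimethoxyphenyl)-2,6-dihydroxy-2,3,5,6-tetrahydrobenzo[1,2-b:5,4-b′]difuran-4-carboxylate (anomeric mixture) | COC(=O)c1c2[C@@H](c3cc(OC)cc(OC)c3)C(O)Oc2cc2OC(O)[C@H](c3cc(OC)cc(OC)c3)c12 | intermediate
13 | methyl (3R,5R)-2,6-diacetoxy-3,5-bis(3,5-dimethoxyphenyl)-2,3,5,6-tetrahydrobenzo[1,2-b:5,4-b′]difuran-4-carboxylate (anomeric mixture) | COC(=O)c1c2[C@@H](c3cc(OC)cc(OC)c3)C(OC(C)=O)Oc2cc2OC(OC(C)=O)[C@H](c3cc(OC)cc(OC)c3)c12 | intermediate
14 | 4-bromoanisole | COc1ccc(Br)cc1 | starting material
15 | 4-methoxyphenyllithium (not isolated) | COc1ccc([Li])cc1 | intermediate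
16 | bis(4-methoxyphenyl)zinc | COc1ccc([Zn]c2ccc(OC)cc2)cc1 | intermediate
17 | methyl (2R,3R,5R)-6-acetoxy-3,5-bis(3,5-dimethoxyphenyl)-2-(4-methoxyphenyl)-2,3,5,6-tetrahydrobenzo[1,2-b:5,4-b′]difuran-4-carboxylate (not isolated) | COC(=O)c1c2[C@@H](c3cc(OC)cc(OC)c3)[C@H](c3ccc(OC)cc3)Oc2cc2OC(OC(C)=O)[C@H](c3cc(OC)cc(OC)c3)c12 | intermediate
18 | methyl (2R,3R,5R,6R)-3,5-bis(3,5-dimethoxyphenyl)-2,6-bis(4-methoxyphenyl)-2,3,5,6-tetrahydrobenzo[1,2-b:5,4-b′]difuran-4-carboxylate | COC(=O)c1c2[C@@H](c3cc(OC)cc(OC)c3)[C@H](c3ccc(OC)cc3)Oc2cc2O[C@@H](c3ccc(OC)cc3)[C@H](c3cc(OC)cc(OC)c3)c12 | intermediate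
19 | [(2R,3R,5R,6R)-3,5-bis(3,5-dimethoxyphenyl)-2,6-bis(4-methoxyphenyl)-2,3,5,6-tetrahydrobenzo[1,2-b:5,4-b′]difuran-4-yl]methanol | OCc1c2[C@@H](c3cc(OC)cc(OC)c3)[C@H](c3ccc(OC)cc3)Oc2cc2O[C@@H](c3ccc(OC)cc3)[C@H](c3cc(OC)cc(OC)c3)c12 | intermediate
20 | (2R,3R,5R,6R)-3,5-bis(3,5-dimethoxyphenyl)-2,6-bis(4-methoxyphenyl)-2,3,5,6-tetrahydrobenzo[1,2-b:5,4-b′]difuran-4-carbaldehyde | O=Cc1c2[C@@H](c3cc(OC)cc(OC)c3)[C@H](c3ccc(OC)cc3)Oc2cc2O[C@@H](c3ccc(OC)cc3)[C@H](c3cc(OC)cc(OC)c3)c12 | intermediate
21 | 2,4-dimethoxybenzyl alcohol | COc1ccc(CO)c(OC)c1 | starting material
22 | triethyl phosphite | CCOP(OCC)OCC | starting material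
23 | diethyl (2,4-dimethoxybenzyl)phosphonate | CCOP(=O)(Cc1ccc(OC)cc1OC)OCC | intermediate
24 | (2R,3R,5R,6R)-4-[(E)-2-(2,4-dimethoxyphenyl)ethenyl]-3,5-bis(3,5-dimethoxyphenyl)-2,6-bis(4-methoxyphenyl)-2,3,5,6-tetrahydrobenzo[1,2-b:5,4-b′]difuran | COc1ccc(/C=C/c2c3[C@@H](c4cc(OC)cc(OC)c4)[C@H](c4ccc(OC)cc4)Oc3cc3O[C@@H](c4ccc(OC)cc4)[C@H](c4cc(OC)cc(OC)c4)c23)c(OC)c1 | intermediate
25 | octamethyl ether of the target: (2R,3R)-dihydrofuran A, (2′R,3′R)-dihydrofuran B, ring F bridged to the central ring by (R)-CH(2,4-dimethoxyphenyl)–CH2 | COc1ccc([C@@H]2Oc3cc4c5c(c3[C@H]2c2cc(OC)cc(OC)c2)C[C@H](c2ccc(OC)cc2OC)c2c(OC)cc(OC)cc2[C@H]5[C@H](c2ccc(OC)cc2)O4)cc1 | intermediate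
26 | CNP0154047.1: central benzene fused to trans-(2R,3R)-2-(4-hydroxyphenyl)-3-(3,5-dihydroxyphenyl)dihydrofuran A and to trans-(2′R,3′R)-2′-(4-hydroxyphenyl)dihydrofuran B, whose C3′ resorcinol ring F is linked from its ortho carbon through (R)-CH(2,4-dihydroxyphenyl)–CH2 to the central-ring carbon between C3 and C3′ | Oc1ccc([C@@H]2Oc3cc4c5c(c3[C@H]2c2cc(O)cc(O)c2)C[C@H](c2ccc(O)cc2O)c2c(O)cc(O)cc2[C@H]5[C@H](c2ccc(O)cc2)O4)cc1 | target

Total step count: 15 (13 in the main line and two reagent preparations, steps 8 and 12). Longest linear sequence: 13 steps (steps 1–7, 9–11, 13–15).

Least certain steps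

Step 9 (key step). What may go wrong: loss of the doubly benzylic C3 proton from the oxocarbenium ion (aromatisation to a benzofuran, which erases C3), sluggish second ionisation beside the electron-poor ring, or aryl transfer from zinc to boron that consumes the nucleophile. Fallback: the order of bond formation at C2 is reversed, with the C2–aryl bond made by carbonyl addition and the C2–O bond by cationic ring closure. The fallback sets out from 12. Commercial 4-MeOC6H4MgBr with CeCl3 (excess, THF, −78 °C) adds to the aldehyde form released from the metal lactolate and should give methyl 2,6-bis[(1R)-1-(3,5-dimethoxyphenyl)-2-hydroxy-2-(4-methoxyphenyl)ethyl]-3,5-dihydroxybenzoate F1 as a mixture at the carbinol carbons. Catalytic TsOH·H2O in CH2Cl2 at 0 °C then ionises each 4-methoxybenzylic alcohol, and the neighbouring phenol closes the ring (5-exo) to the thermodynamically favoured trans isomer. The fallback returns to the route at 18.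

Step 1. What may go wrong: stalling after the first formylation, because the ring is deactivated by the first-installed formyl equivalent and crowded by the ester. Fallback: halogenation followed by cross-coupling and oxidative cleavage, setting out from 1. NBS (2.2 equiv, MeCN) should give methyl 2,6-dibromo-3,5-dimethoxybenzoate F2. Twofold Suzuki–Miyaura coupling with CH2=CHBF3K (Pd(OAc)2, SPhos, K2CO3, toluene/H2O, 90 °C) gives methyl 2,6-diethenyl-3,5-dimethoxybenzoate F3. Lemieux–Johnson cleavage (OsO4 cat., NaIO4, 2,6-lutidine, dioxane/H2O) returns to the route at 2.

Step 5. What may go wrong: slow insertion into the twisted, doubly ortho-substituted nitroalkenes so that protodeboronation wins, or weaker facial control in the second addition with build-up of the meso diastereomer. Fallback: a different catalytic manifold, setting out from 6. Aryl transfer is run with cationic divalent palladium (Pd(O2CCF3)2, chiral pyridine–oxazoline ligand, MeOH, 40 °C, air), in which an aryl–palladium species adds to the nitroalkene and the nitronate is protonated at once by the solvent, without base. The ligand antipode is again chosen for Re-face delivery. The fallback returns at 8 and makes no new compound.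

Step 6. What may go wrong: enolisation of the transient aldehyde before lactol closure, which would erode the C3 configuration, or reduction stopping at the oxime stage. Fallback: stepwise reduction and transoximation in place of the Nef reaction, setting out from 8. SnCl2·2H2O with PhSH and Et3N (THF, rt) should reduce both primary nitro groups to give methyl 2,6-bis[(1R)-1-(3,5-dimethoxyphenyl)-2-(hydroxyimino)ethyl]-3,5-bis(methoxymethoxy)benzoate F4. Aqueous HCHO with HCl in THF/MeOH then removes the acetals and transfers the oxime to formaldehyde, so the aldehyde is set free only in acid and beside the free phenol. The fallback returns at 12.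

Step 13. What may go wrong: slow addition of the phosphonate anion to the doubly ortho-substituted aldehyde, leaving time for base-induced deprotonation at C3 and ring opening by β-elimination. Fallback: reversal of polarity, setting out from 19. CBr4/PPh3 (CH2Cl2, 0 °C) gives the benzylic bromide (4-bromomethyl analogue of 19) F5. P(OEt)3 at 120 °C (Michaelis–Arbuzov) gives the core phosphonate (diethyl phosphonomethyl analogue) F6. Deprotonation with KOtBu and addition of commercial, unhindered 2,4-dimethoxybenzaldehyde then returns to the route at 24.

Step 4. What may go wrong: capture of the nitroaldol or nitro-Mannich intermediate by the flanking methyl ester (five-membered lactonisation or lactamisation at the benzylic oxygen or nitrogen) before elimination, which would consume one arm together with the ester. Fallback: olefination followed by radical nitration of the alkene, so that no benzylic alkoxide or amine ever sits beside the ester; it sets out from 4. Twofold Wittig methylenation (Ph3PCH3Br, KOtBu, THF, 0 °C) gives methyl 2,6-diethenyl-3,5-bis(methoxymethoxy)benzoate F7. Nitration of both vinyl groups with AgNO2 and TEMPO (4 Å molecular sieves, ClCH2CH2Cl, 70 °C) proceeds by addition of the NO2 radical to the terminal carbon, trapping of the benzylic radical by TEMPO and loss of the hydroxylamine, and should give the (E)-nitroalkenes. The fallback returns to the route at 6.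

## Further compounds

F1 | step 9 | methyl 2,6-bis[(1R)-1-(3,5-dimethoxyphenyl)-2-hydroxy-2-(4-methoxyphenyl)ethyl]-3,5-dihydroxybenzoate (mixture at the carbinol carbons) | COC(=O)c1c([C@@H](c2cc(OC)cc(OC)c2)C(O)c4ccc(OC)cc4)c(O)cc(O)c1[C@@H](c3cc(OC)cc(OC)c3)C(O)c5ccc(OC)cc5
F2 | step 1 | methyl 2,6-dibromo-3,5-dimethoxybenzoate | COC(=O)c1c(Br)c(OC)cc(OC)c1Br
F3 | step 1 | methyl 2,6-diethenyl-3,5-dimethoxybenzoate | COC(=O)c1c(C=C)c(OC)cc(OC)c1C=C
F0 | step 5 | none | none
F4 | step 6 | methyl 2,6-bis[(1R)-1-(3,5-dimethoxyphenyl)-2-(hydroxyimino)ethyl]-3,5-bis(methoxymethoxy)benzoate | COC(=O)c1c([C@@H](c2cc(OC)cc(OC)c2)C=NO)c(OCOC)cc(OCOC)c1[C@@H](c3cc(OC)cc(OC)c3)C=NO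
F5 | step 13 | (2R,3R,5R,6R)-4-(bromomethyl)-3,5-bis(3,5-dimethoxyphenyl)-2,6-bis(4-methoxyphenyl)-2,3,5,6-tetrahydrobenzo[1,2-b:5,4-b′]difuran | BrCc1c2[C@@H](c3cc(OC)cc(OC)c3)[C@H](c3ccc(OC)cc3)Oc2cc2O[C@@H](c3ccc(OC)cc3)[C@H](c3cc(OC)cc(OC)c3)c12
F6 | step 13 | diethyl {[(2R,3R,5R,6R)-3,5-bis(3,5-dimethoxyphenyl)-2,6-bis(4-methoxyphenyl)-2,3,5,6-tetrahydrobenzo[1,2-b:5,4-b′]difuran-4-yl]methyl}phosphonate | CCOP(=O)(Cc1c2[C@@H](c3cc(OC)cc(OC)c3)[C@H](c3ccc(OC)cc3)Oc2cc2O[C@@H](c3ccc(OC)cc3)[C@H](c3cc(OC)cc(OC)c3)c12)OCC
F7 | step 4 | methyl 2,6-diethenyl-3,5-bis(methoxymethoxy)benzoate | COC(=O)c1c(C=C)c(OCOC)cc(OCOC)c1C=C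
A1 | alternative 1 | methyl 2,4-bis(benzyloxy)-7,9-dimethoxy-10-oxo-10,11-dihydro-5H-dibenzo[a,d][7]annulene-5-carboxylate (C5 configurationally labile) | COC(=O)C1c2cc(OC)cc(OC)c2C(=O)Cc2cc(OCc3ccccc3)cc(OCc3ccccc3)c21
A2 | alternative 1 | 3,5-dimethoxy-2-(trimethylsilyl)phenyl trifluoromethanesulfonate | COc1cc(OC)c([Si](C)(C)C)c(OS(=O)(=O)C(F)(F)F)c1
A3 | alternative 1 | methyl 5,7-bis(benzyloxy)-2-oxo-2,3-dihydro-1H-indene-1-carboxylate | COC(=O)C1C(=O)Cc2cc(OCc3ccccc3)cc(OCc3ccccc3)c12
A4 | alternative 2 | dimethyl (2R,3R)-6-(benzyloxy)-2-(4-methoxyphenyl)-2,3-dihydro-1-benzofuran-3,4-dicarboxylate (trans) | COC(=O)c1cc(OCc2ccccc2)cc2O[C@@H](c3ccc(OC)cc3)[C@H](C(=O)OC)c12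
A5 | alternative 2 | methyl (2R)-7-(benzyloxy)-2-(4-methoxyphenyl)-4-oxo-3,4-dihydro-2H-chromene-5-carboxylate | COC(=O)c1cc(OCc2ccccc2)cc2O[C@@H](c3ccc(OC)cc3)CC(=O)c12
A6 | alternative 3 | twofold-symmetric bis(trans-2,3-diaryl-dihydrofuran) stilbene octamethyl ether (identical with 24) | COc1ccc([C@@H]2Oc3cc4c(c(/C=C/c5ccc(OC)cc5OC)c3[C@H]2c2cc(OC)cc(OC)c2)[C@@H](c2cc(OC)cc(OC)c2)[C@H](c2ccc(OC)cc2)O4)cc1
A7 | alternative 3 | 4,6-bis[(3,5-dimethoxyphenyl)(hydroxy)methyl]-5-[(E)-2-(2,4-dimethoxyphenyl)ethenyl]benzene-1,3-diol | COc1ccc(/C=C/c2c(C(O)c3cc(OC)cc(OC)c3)c(O)cc(O)c2C(O)c4cc(OC)cc(OC)c4)c(OC)c1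
A8 | alternative 3 | (2R,5R)-1-(4-methoxybenzyl)-2,5-dimethylthiolan-1-ium tetrafluoroborate | C[C@@H]1CC[C@@H](C)[S+]1Cc1ccc(OC)cc1.F[B-](F)(F)F
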